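**Retrosynthetic overview**
- Target ⇐ (13S,14R)-triol (C-14 mono-acetate through a cyclic orthoacetate) ⇐ Sharpless epoxidation and Payne opening of a (13E)-allylic alcohol ⇐ Negishi carboalumination of a terminal alkyne; CO2Me ⇐ C-18 CH2OH.
- Rearranged decalin ⇐ one acyclic (S)-epoxy-(4Z,8Z)-dienyne in a single cation–olefin cascade: ring A first (C-4–C-5), then ring B (C-10–C-9), then H-9→C-8 and CH3-20→C-9 shifts and loss of H-1, as in the copalyl→halimadienyl pathway.
- The 2,2-disubstituted epoxide (opened with inversion at C-4) fixes absolute configuration; the Z geometry of both chain olefins fixes C-5, C-8 and C-9.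
- Polyene ⇐ two B-alkyl Suzuki couplings of (Z)-vinyl iodides (Stork–Zhao) onto (S)-2-allyl-2-methyloxirane ⇐ acrolein, pent-4-yn-1-ol, methallyl alcohol.

Assumption: the SMILES is taken literally, so H-5 lies on the same face as the C-8 and C-9 methyl groups (the C-5 epimer of the usual ent-halim-1(10)-ene pattern), which is why both chain olefins are built Z; halimane numbering (C-1 to C-20) is used for positions.

**Route**

Step 1
Reactants: 1 acrolein
Product: 2 (3Z)-4-iodopenta-1,3-diene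
Conditions: EtPPh3I, n-BuLi, THF, 0 °C; iodine, −78 °C; NaN(SiMe3)2, −78 °C; then 1, −78 → −20 °C (product kept as a cold solution)
Reagents that add atoms: ethyltriphenylphosphonium iodide CC[P+](c1ccccc1)(c1ccccc1)c1ccccc1.[I-]; iodine [I][I]
Why: Stork–Zhao–Wittig olefination, in which the α-iodo ylide Ph3P=C(iodo)CH3 adds to the aldehyde under kinetic control to give the (Z)-iodoalkene (iodine cis to the vinyl group); no stereocentre is formed.

Step 2
Reactants: 3 pent-4-yn-1-ol
Product: 4 pent-4-ynal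
Conditions: PhI(OAc)2, 2,2,6,6-tetramethylpiperidin-1-oxyl (TEMPO, 10 mol %), CH2Cl2, rt
Reagents that add atoms: none
Why: Oxoammonium-mediated (TEMPO) alcohol oxidation stops cleanly at the aldehyde and leaves the terminal alkyne untouched.

Step 3
Reactants: 4 pent-4-ynal
Product: 5 (5Z)-6-iodohept-5-en-1-yne
Conditions: EtPPh3I, n-BuLi, THF, 0 °C; iodine, −78 °C; NaN(SiMe3)2, −78 °C; then 4, −78 → −20 °C
Reagents that add atoms: ethyltriphenylphosphonium iodide CC[P+](c1ccccc1)(c1ccccc1)c1ccccc1.[I-]; iodine [I][I]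
Why: Stork–Zhao–Wittig olefination as in step 1, giving the (Z)-iodoalkene with iodine cis to the alkyl chain, which later becomes the Z C-8/C-9 olefin.

Step 4
Reactants: 6 2-methylprop-2-en-1-ol
Product: 8 (S)-2-methylglycidyl tosylate, via (R)-2-methylglycidol 7 (not isolated)
Conditions: Ti(OiPr)4 (5 mol %), D-(−)-diisopropyl tartrate (6 mol %), t-BuOOH, 4 Å molecular sieves, CH2Cl2, −20 °C; then TsCl, Et3N, 4-(dimethylamino)pyridine (cat.), −10 °C
Reagents that add atoms: tert-butyl hydroperoxide CC(C)(C)OO; 4-toluenesulfonyl chloride Cc1ccc(cc1)S(Cl)(=O)=O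
Why: Katsuki–Sharpless asymmetric epoxidation with the D-(−)-tartrate catalyst sets the quaternary centre that becomes C-4 as (R)-2-methylglycidol, which is sulfonylated in situ (the descriptor becomes S only through the CIP priority switch).

Step 5
Reactants: 8 (S)-2-methylglycidyl tosylate
Product: 10 (2S)-2-allyl-2-methyloxirane, via tosyloxy alcohol 9 (not isolated)
Conditions: CH2=CHMgBr, CuI (10 mol %), THF, −40 → 0 °C; then NaOH (aq), rt
Reagents that add atoms: vinylmagnesium bromide C=C[Mg]Br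
Why: Copper-catalysed Grignard opening at the unsubstituted epoxide carbon followed by Williamson closure of the tertiary alkoxide onto the primary tosylate; no bond to the stereocentre is broken, so its configuration is kept.

Step 6
Reactants: 10 (2S)-2-allyl-2-methyloxirane; 2 (3Z)-4-iodopenta-1,3-diene
Product: 12 (2S)-2-methyl-2-[(4Z)-4-methylhepta-4,6-dien-1-yl]oxirane, via alkylborane 11 (not isolated)
Conditions: 9-borabicyclo[3.3.1]nonane (9-BBN-H), THF, 0 °C → rt; then 2, Pd(dppf)Cl2 (5 mol %; dppf = 1,1'-bis(diphenylphosphino)ferrocene), AsPh3, K3PO4 (aq), DMF, rt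
Reagents that add atoms: none
Why: Anti-Markovnikov hydroboration of the terminal alkene and B-alkyl Suzuki–Miyaura coupling, which proceeds with retention at the vinyl iodide and so gives the Z C-5/C-10 olefin.

Step 7
Reactants: 12 (2S)-2-methyl-2-[(4Z)-4-methylhepta-4,6-dien-1-yl]oxirane; 5 (5Z)-6-iodohept-5-en-1-yne
Product: 14 (2S)-2-[(4Z,8Z)-4,8-dimethyltrideca-4,8-dien-12-yn-1-yl]-2-methyloxirane, via alkylborane 13 (not isolated)
Conditions: 9-BBN-H (1.0 equiv), THF, 0 °C → rt; then 5, Pd(dppf)Cl2 (5 mol %), AsPh3, K3PO4 (aq), DMF, rt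
Reagents that add atoms: none
Why: 9-BBN-H adds only to the terminal vinyl group of the diene (boron at C-7) and the B-alkyl Suzuki–Miyaura coupling again retains the iodide geometry, giving the Z C-8/C-9 olefin.

Step 8
Reactants: 14 (2S)-2-[(4Z,8Z)-4,8-dimethyltrideca-4,8-dien-12-yn-1-yl]-2-methyloxirane
Product: 16 [(1S,5S,6R,8aR)-5-(but-3-yn-1-yl)-1,5,6-trimethyl-1,2,3,5,6,7,8,8a-octahydronaphthalen-1-yl]methanol, via silyl ether 15 (not isolated)
Conditions: iPr3SiOTf (1.2 equiv), 2,6-di-tert-butyl-4-methylpyridine (1.5 equiv), CH2Cl2, −78 → −40 °C; then HF·pyridine, THF, 0 °C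
Reagents that add atoms: none
Why: Proposed new method: silyl-triflate activation lets the C-5/C-10 olefin open the (S)-epoxide at C-4 with inversion in a chair transition state (CH2OSi equatorial, so C-4 and C-5 are set together), the Z geometry of that olefin forces the cis H-5/CH3-20 relationship (Stork–Eschenmoser) and the Z C-8/C-9 olefin places H-9 trans to CH3-20; the conformationally mobile cis-fused C-8 cation then passes H-9 to C-8 and CH3-20 to C-9 suprafacially (setting C-8 and C-9), the electron-withdrawing C-4 substituent stops the shifts at C-10, and loss of the exposed H-1 (H-5 is flanked by the two methyls on its face) gives the 1(10)-ene, while the bulky silyl ether cannot close an 18,10-ether and the hindered pyridine removes TfOH so the olefin is not re-protonated; the closest known reaction types are the Lewis-acid epoxy-polyene cyclisation and the BF3-induced 1,2-hydride/1,2-methyl (friedo) shift of labdanyl and drimanyl cations.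

Step 9
Reactants: 16 [(1S,5S,6R,8aR)-5-(but-3-yn-1-yl)-1,5,6-trimethyl-1,2,3,5,6,7,8,8a-octahydronaphthalen-1-yl]methanol
Product: 18 methyl (1S,5S,6R,8aR)-5-(but-3-yn-1-yl)-1,5,6-trimethyl-1,2,3,5,6,7,8,8a-octahydronaphthalene-1-carboxylate, via carboxylic acid 17 (not isolated)
Conditions: TEMPO (cat.), NaOCl (cat.), NaClO2, MeCN/phosphate buffer (pH 6.7), 35 °C; then Me3SiCHN2, MeOH/PhMe, 0 °C
Reagents that add atoms: sodium chlorite [Na+].[O-]Cl=O; trimethylsilyldiazomethane C[Si](C)(C)C=[N+]=[N-]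
Why: TEMPO/chlorite oxidation takes the neopentyl primary alcohol to the acid without touching the olefin or alkyne, and O-methylation with the diazoalkane gives the hindered C-4 ester.

Step 10
Reactants: 18 methyl (1S,5S,6R,8aR)-5-(but-3-yn-1-yl)-1,5,6-trimethyl-1,2,3,5,6,7,8,8a-octahydronaphthalene-1-carboxylate
Product: 20 methyl (1S,5S,6R,8aR)-5-[(3E)-5-hydroxy-3-methylpent-3-en-1-yl]-1,5,6-trimethyl-1,2,3,5,6,7,8,8a-octahydronaphthalene-1-carboxylate, via alkenylalane 19 (not isolated)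
Conditions: AlMe3 (3 equiv), Cp2ZrCl2 (20 mol %), H2O (1 equiv), CH2Cl2, −23 °C; then (CH2O)n, THF, 0 °C → rt
Reagents that add atoms: trimethylaluminium C[Al](C)C; paraformaldehyde (formaldehyde) C=O
Why: Negishi zirconium-catalysed carboalumination adds CH3 and Al syn across the terminal alkyne (hence the 13E olefin) and the alkenylalane is hydroxymethylated by formaldehyde, the α-quaternary ester being too hindered to react.

Step 11
Reactants: 20 methyl (1S,5S,6R,8aR)-5-[(3E)-5-hydroxy-3-methylpent-3-en-1-yl]-1,5,6-trimethyl-1,2,3,5,6,7,8,8a-octahydronaphthalene-1-carboxylate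
Product: 21 methyl (1S,5S,6R,8aR)-5-{2-[(2S,3S)-3-(hydroxymethyl)-2-methyloxiran-2-yl]ethyl}-1,5,6-trimethyl-1,2,3,5,6,7,8,8a-octahydronaphthalene-1-carboxylate
Conditions: Ti(OiPr)4 (10 mol %), L-(+)-diisopropyl tartrate (12 mol %), t-BuOOH, 4 Å molecular sieves, CH2Cl2, −20 °C
Reagents that add atoms: tert-butyl hydroperoxide CC(C)(C)OO
Why: Katsuki–Sharpless asymmetric epoxidation is reagent-controlled and specific for the allylic alcohol (the ring olefin is inert), giving the (13S,14S)-epoxide as with geraniol-type substrates and the L-(+)-tartrate.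

Step 12
Reactants: 21 methyl (1S,5S,6R,8aR)-5-{2-[(2S,3S)-3-(hydroxymethyl)-2-methyloxiran-2-yl]ethyl}-1,5,6-trimethyl-1,2,3,5,6,7,8,8a-octahydronaphthalene-1-carboxylate
Product: 23 methyl (1S,5S,6R,8aR)-1,5,6-trimethyl-5-[(3S,4R)-3,4,5-trihydroxy-3-methylpentyl]-1,2,3,5,6,7,8,8a-octahydronaphthalene-1-carboxylate, via terminal epoxide 22 (not isolated)
Conditions: NaOH (0.5 M aq), t-BuOH, 70 °C
Reagents that add atoms: water O
Why: Payne rearrangement: the C-15 alkoxide attacks C-14 with inversion to give the 14,15-epoxide, which hydroxide opens at primary C-15, so C-13 is retained (S) and C-14 inverted (R), the anti-triol that dihydroxylation of the E olefin cannot give; the hindered C-4 ester survives.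

Step 13
Reactants: 23 methyl (1S,5S,6R,8aR)-1,5,6-trimethyl-5-[(3S,4R)-3,4,5-trihydroxy-3-methylpentyl]-1,2,3,5,6,7,8,8a-octahydronaphthalene-1-carboxylate
Product: 25 methyl (1S,5S,6R,8aR)-5-[(3S,4R)-4-acetoxy-3,5-dihydroxy-3-methylpentyl]-1,5,6-trimethyl-1,2,3,5,6,7,8,8a-octahydronaphthalene-1-carboxylate, via cyclic orthoester 24 (not isolated)
Conditions: MeC(OMe)3, pyridinium 4-toluenesulfonate (cat.), CH2Cl2, rt; then AcOH/H2O (4:1), 0 °C → rt
Reagents that add atoms: trimethyl orthoacetate CC(OC)(OC)OC; water O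
Why: Orthoester-mediated regioselective mono-acylation: the primary/secondary 14,15-diol forms the five-membered cyclic orthoacetate, whose kinetic acid hydrolysis via the dioxolan-2-ylium ion releases the primary hydroxyl and leaves the acetate on secondary O-14, with the tertiary 13-OH untouched.

**Compound list**

1 | acrolein (prop-2-enal) | C=CC=O | starting material
2 | (3Z)-4-iodopenta-1,3-diene | I/C(C)=C\C=C | intermediate
3 | pent-4-yn-1-ol | C#CCCCO | starting material
4 | pent-4-ynal | C#CCCC=O | intermediate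
5 | (5Z)-6-iodohept-5-en-1-yne | I/C(C)=C\CCC#C | intermediate
6 | 2-methylprop-2-en-1-ol (methallyl alcohol) | C=C(C)CO | starting material
7 | (R)-2-methylglycidol, [(2R)-2-methyloxiran-2-yl]methanol | C[C@@]1(CO)CO1 | intermediate (not isolated)
8 | (S)-2-methylglycidyl tosylate | C[C@@]1(COS(=O)(=O)c2ccc(C)cc2)CO1 | intermediate
9 | (2S)-2-hydroxy-2-methylpent-4-en-1-yl 4-toluenesulfonate | C=CC[C@](C)(O)COS(=O)(=O)c1ccc(C)cc1 | intermediate (not isolated)
10 | (2S)-2-allyl-2-methyloxirane | C=CC[C@@]1(C)CO1 | intermediate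
11 | 9-{3-[(2S)-2-methyloxiran-2-yl]propyl}-9-borabicyclo[3.3.1]nonane | C[C@]1(CCCB2C3CCCC2CCC3)CO1 | intermediate (not isolated)
12 | (2S)-2-methyl-2-[(4Z)-4-methylhepta-4,6-dien-1-yl]oxirane | C=C/C=C(C)\CCC[C@@]1(C)CO1 | intermediate
13 | 9-{(3Z)-4-methyl-7-[(2S)-2-methyloxiran-2-yl]hept-3-en-1-yl}-9-borabicyclo[3.3.1]nonane | C[C@]1(CCC/C(C)=C\CCB2C3CCCC2CCC3)CO1 | intermediate (not isolated)
14 | (2S)-2-[(4Z,8Z)-4,8-dimethyltrideca-4,8-dien-12-yn-1-yl]-2-methyloxirane | C#CCC/C=C(C)\CC/C=C(C)\CCC[C@@]1(C)CO1 | intermediate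
15 | triisopropylsilyl ether of 16 | CC(C)[Si](OC[C@@]1(C)CCC=C2[C@H]1CC[C@@H](C)[C@]2(C)CCC#C)(C(C)C)C(C)C | intermediate (not isolated)
16 | [(1S,5S,6R,8aR)-5-(but-3-yn-1-yl)-1,5,6-trimethyl-1,2,3,5,6,7,8,8a-octahydronaphthalen-1-yl]methanol (halimane numbering: 4S,5R,8R,9S; 5α-H, 8α-CH3, 9α-CH3, 1(10)-ene) | OC[C@@]1(C)CCC=C2[C@H]1CC[C@@H](C)[C@]2(C)CCC#C | intermediate
17 | (1S,5S,6R,8aR)-5-(but-3-yn-1-yl)-1,5,6-trimethyl-1,2,3,5,6,7,8,8a-octahydronaphthalene-1-carboxylic acid | OC(=O)[C@@]1(C)CCC=C2[C@H]1CC[C@@H](C)[C@]2(C)CCC#C | intermediate (not isolated)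
18 | methyl (1S,5S,6R,8aR)-5-(but-3-yn-1-yl)-1,5,6-trimethyl-1,2,3,5,6,7,8,8a-octahydronaphthalene-1-carboxylate | COC(=O)[C@@]1(C)CCC=C2[C@H]1CC[C@@H](C)[C@]2(C)CCC#C | intermediate
19 | (E)-alkenyl(dimethyl)alane from 18 (Al on C-14, new CH3 on C-13) | COC(=O)[C@@]1(C)CCC=C2[C@H]1CC[C@@H](C)[C@]2(C)CC/C(C)=C/[Al](C)C | intermediate (not isolated)
20 | methyl (1S,5S,6R,8aR)-5-[(3E)-5-hydroxy-3-methylpent-3-en-1-yl]-1,5,6-trimethyl-1,2,3,5,6,7,8,8a-octahydronaphthalene-1-carboxylate | COC(=O)[C@@]1(C)CCC=C2[C@H]1CC[C@@H](C)[C@]2(C)CC/C(C)=C/CO | intermediate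
21 | methyl (1S,5S,6R,8aR)-5-{2-[(2S,3S)-3-(hydroxymethyl)-2-methyloxiran-2-yl]ethyl}-1,5,6-trimethyl-1,2,3,5,6,7,8,8a-octahydronaphthalene-1-carboxylate | COC(=O)[C@@]1(C)CCC=C2[C@H]1CC[C@@H](C)[C@]2(C)CC[C@]3(C)O[C@H]3CO | intermediate
22 | methyl (1S,5S,6R,8aR)-5-{(3S)-3-hydroxy-3-[(2R)-oxiran-2-yl]butyl}-1,5,6-trimethyl-1,2,3,5,6,7,8,8a-octahydronaphthalene-1-carboxylate | COC(=O)[C@@]1(C)CCC=C2[C@H]1CC[C@@H](C)[C@]2(C)CC[C@](C)(O)[C@H]3CO3 | intermediate (not isolated)
23 | methyl (1S,5S,6R,8aR)-1,5,6-trimethyl-5-[(3S,4R)-3,4,5-trihydroxy-3-methylpentyl]-1,2,3,5,6,7,8,8a-octahydronaphthalene-1-carboxylate | COC(=O)[C@@]1(C)CCC=C2[C@H]1CC[C@@H](C)[C@]2(C)CC[C@](C)(O)[C@@H](CO)O | intermediate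
24 | 14,15-O-(1-methoxyethylidene) cyclic orthoacetate of 23 (orthoester carbon unassigned) | COC(=O)[C@@]1(C)CCC=C2[C@H]1CC[C@@H](C)[C@]2(C)CC[C@](C)(O)[C@H]3COC(C)(OC)O3 | intermediate (not isolated)
25 | methyl (1S,5S,6R,8aR)-5-[(3S,4R)-4-acetoxy-3,5-dihydroxy-3-methylpentyl]-1,5,6-trimethyl-1,2,3,5,6,7,8,8a-octahydronaphthalene-1-carboxylate (CNP0210069.1) | COC(=O)[C@@]1(C)CCC=C2[C@H]1CC[C@@H](C)[C@]2(C)CC[C@](C)(O)[C@@H](CO)OC(C)=O | target

**Step count and risks**

Total: 13 steps. Longest linear sequence: 10 steps (6 → 25, steps 4 to 13); the two iodide branches are 1 and 2 steps.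

Most likely to fail, in this order:

Step 8. The cascade has no direct precedent in the cis-fused series. Expected failure modes:
- the C-8 cation loses a proton before H-9 migrates, giving unrearranged cis-labdadienes;
- the C-10 cation loses H-5, giving the 5(10)-ene;
- cyclisation through the chair with axial CH2OSi, giving the C-4-epimeric, otherwise antipodal diastereomer;
- elimination or 1,2-hydride shift at the activated epoxide before ring closure.

The fallback sets out from 14 and comes back at 18, and separates ring formation from rearrangement. Compound 14 is cyclised alone with MeAlCl2 (CH2Cl2, −78 °C) to the unrearranged cis-fused alcohol [(1S,4aS,5R,8aR)-5-(but-3-yn-1-yl)-1,4a-dimethyl-6-methylidenedecahydronaphthalen-1-yl]methanol F1 (5-H cis to the C-10 methyl, 9-H trans to it; the 7-ene isomer converges). F1 is oxidised and methylated as in step 9 to methyl (1S,4aS,5R,8aR)-5-(but-3-yn-1-yl)-1,4a-dimethyl-6-methylidenedecahydronaphthalene-1-carboxylate F2. F2, which no longer carries a nucleophilic C-18 oxygen, is then treated with BF3·OEt2 (CH2Cl2, −50 → −5 °C) to trigger the 1,2-hydride and 1,2-methyl shifts, giving 18.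

Step 12. The Payne sequence needs hot aqueous base next to an ester and must outrun direct opening of the trisubstituted epoxide. The fallback sets out from 20 and comes back at 23. Compound 20 is epoxidised with the D-(−)-tartrate catalyst instead, giving methyl (1S,5S,6R,8aR)-5-{2-[(2R,3R)-3-(hydroxymethyl)-2-methyloxiran-2-yl]ethyl}-1,5,6-trimethyl-1,2,3,5,6,7,8,8a-octahydronaphthalene-1-carboxylate F3. F3 is hydrolysed with dilute HClO4 in THF/H2O at 0 °C; water opens the tertiary C-13 with inversion and C-14 is retained, which gives the same (13S,14R)-triol 23.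

Step 13. The cyclic orthoester may also engage the tertiary 13-OH, and the secondary acetate can migrate to O-15. The fallback sets out from 23 and ends at 25, using a protecting group instead. TBSCl/imidazole (DMF, 0 °C) gives methyl (1S,5S,6R,8aR)-5-[(3S,4R)-5-(tert-butyldimethylsilyloxy)-3,4-dihydroxy-3-methylpentyl]-1,5,6-trimethyl-1,2,3,5,6,7,8,8a-octahydronaphthalene-1-carboxylate F4. Ac2O with 4-(dimethylamino)pyridine in pyridine acetylates only the secondary hydroxyl, giving methyl (1S,5S,6R,8aR)-5-[(3S,4R)-4-acetoxy-5-(tert-butyldimethylsilyloxy)-3-hydroxy-3-methylpentyl]-1,5,6-trimethyl-1,2,3,5,6,7,8,8a-octahydronaphthalene-1-carboxylate F5. Buffered HF·pyridine (THF, 0 °C) removes the silyl group without acyl migration to give 25.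

**Further compounds**

F1 | step 8 | [(1S,4aS,5R,8aR)-5-(but-3-yn-1-yl)-1,4a-dimethyl-6-methylidenedecahydronaphthalen-1-yl]methanol | OC[C@@]1(C)CCC[C@]2(C)[C@H]1CCC(=C)[C@H]2CCC#C
F2 | step 8 | methyl (1S,4aS,5R,8aR)-5-(but-3-yn-1-yl)-1,4a-dimethyl-6-methylidenedecahydronaphthalene-1-carboxylate | COC(=O)[C@@]1(C)CCC[C@]2(C)[C@H]1CCC(=C)[C@H]2CCC#C
F3 | step 12 | methyl (1S,5S,6R,8aR)-5-{2-[(2R,3R)-3-(hydroxymethyl)-2-methyloxiran-2-yl]ethyl}-1,5,6-trimethyl-1,2,3,5,6,7,8,8a-octahydronaphthalene-1-carboxylate | COC(=O)[C@@]1(C)CCC=C2[C@H]1CC[C@@H](C)[C@]2(C)CC[C@@]3(C)O[C@@H]3CO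
F4 | step 13 | methyl (1S,5S,6R,8aR)-5-[(3S,4R)-5-(tert-butyldimethylsilyloxy)-3,4-dihydroxy-3-methylpentyl]-1,5,6-trimethyl-1,2,3,5,6,7,8,8a-octahydronaphthalene-1-carboxylate | COC(=O)[C@@]1(C)CCC=C2[C@H]1CC[C@@H](C)[C@]2(C)CC[C@](C)(O)[C@@H](CO[Si](C)(C)C(C)(C)C)O
F5 | step 13 | methyl (1S,5S,6R,8aR)-5-[(3S,4R)-4-acetoxy-5-(tert-butyldimethylsilyloxy)-3-hydroxy-3-methylpentyl]-1,5,6-trimethyl-1,2,3,5,6,7,8,8a-octahydronaphthalene-1-carboxylate | COC(=O)[C@@]1(C)CCC=C2[C@H]1CC[C@@H](C)[C@]2(C)CC[C@](C)(O)[C@@H](CO[Si](C)(C)C(C)(C)C)OC(C)=O
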